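**Plan**

- Retrosynthesis: the lactol C–O bond is opened to a formyl/carboxyl pair on ring B. The aryl ester C–O bond of the seven-membered dioxepinone (ring A carboxyl oxygen to a ring B carbon) is then cut back to a ring B C–H, and last the diaryl ether C–O bond is cut.
- Enabling feature: ring B carries the ether oxygen para to its phenol and the ester oxygen on the carbon next to the ether carbon. In the precursor that neighbouring carbon is the only C–H of ring B.
- Forward: ring B is built from 5-fluoro-2-hydroxybenzoic acid and joined to the ring A salicylate by SNAr (ether). PhI(OAc)2 then closes the dioxepinone through a six-membered spirolactone and transfer of the acyloxy group, and acid closes the five-membered lactol.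
- Stereochemistry: the single stereocentre, the (R) lactol carbon, is set last by acylative dynamic kinetic resolution and uncovered by neutral enzymatic deacetylation.

Key step: step 11

Assumption: the lactol carbon is a hemiacetal that can epimerise by ring–chain tautomerism; it is taken to hold its configuration in neutral, aprotic medium at or below room temperature, so it is set and released last.

**Route**

Step 1
Reactants: 1 methyl 2,4-dihydroxy-3,6-dimethylbenzoate
Product: 2 methyl 2-hydroxy-4-methoxy-3,6-dimethylbenzoate
Conditions: MeI (1.05 equiv), K2CO3, acetone, reflux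
Reagents that add atoms: iodomethane CI
Why: Williamson O-methylation; the 2-hydroxyl is held in a hydrogen bond to the ester carbonyl, so the 4-hydroxyl is alkylated selectively.

Step 2
Reactants: 3 5-fluoro-2-hydroxybenzoic acid
Product: 5 5-fluoro-3-formyl-2-hydroxybenzoic acid, via Duff iminium 4 (not isolated)
Conditions: (CH2)6N4, CF3CO2H, 85 °C; then 2 M HCl, 60 °C
Reagents that add atoms: hexamethylenetetramine C1N2CN3CN1CN(C2)C3; water O
Why: Duff formylation goes ortho to the phenol, and C3 is the only free ortho or para position because fluorine blocks the para carbon and the carboxyl group the other ortho carbon.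

Step 3
Reactants: 5 5-fluoro-3-formyl-2-hydroxybenzoic acid
Product: 6 tert-butyl 5-fluoro-3-formyl-2-hydroxybenzoate
Conditions: Cl3CC(=NH)OtBu, CH2Cl2/cyclohexane, rt
Reagents that add atoms: tert-butyl 2,2,2-trichloroacetimidate CC(C)(C)OC(=N)C(Cl)(Cl)Cl
Why: Imidate esterification; the carboxylic acid protonates the imidate and captures the tert-butyl cation, while the much less acidic phenol and the aldehyde do not react without a Lewis acid.

Step 4
Reactants: 6 tert-butyl 5-fluoro-3-formyl-2-hydroxybenzoate
Product: 7 tert-butyl 2-(allyloxy)-5-fluoro-3-formylbenzoate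
Conditions: allyl bromide, K2CO3, DMF, 50 °C
Reagents that add atoms: allyl bromide C=CCBr
Why: Williamson etherification of the only acidic hydroxyl; the allyl ether keeps this oxygen from becoming a phenoxide para to fluorine, which would shut down the later SNAr, and is removable under neutral conditions.

Step 5
Reactants: 7 tert-butyl 2-(allyloxy)-5-fluoro-3-formylbenzoate
Product: 8 tert-butyl 2-(allyloxy)-5-fluoro-3-(hydroxymethyl)benzoate
Conditions: NaBH4, MeOH/THF, 0 °C
Reagents that add atoms: none
Why: Borohydride reduction is chemoselective for the aldehyde over the hindered tert-butyl ester and the allyl ether.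

Step 6
Reactants: 8 tert-butyl 2-(allyloxy)-5-fluoro-3-(hydroxymethyl)benzoate
Product: 9 tert-butyl 2-(allyloxy)-3-{[(tert-butyldimethylsilyl)oxy]methyl}-5-fluorobenzoate
Conditions: TBSCl, imidazole, CH2Cl2, rt
Reagents that add atoms: tert-butyldimethylsilyl chloride CC(C)(C)[Si](C)(C)Cl
Why: Standard silylation of a primary benzylic alcohol; the silyl ether tolerates the magnesium amide, carbonate, iodide and palladium steps and falls in the final acid step.

Step 7
Reactants: 9 tert-butyl 2-(allyloxy)-3-{[(tert-butyldimethylsilyl)oxy]methyl}-5-fluorobenzoate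
Product: 11 tert-butyl 6-(allyloxy)-5-{[(tert-butyldimethylsilyl)oxy]methyl}-3-fluoro-2-formylbenzoate, via arylmagnesium chloride 10 (not isolated)
Conditions: TMPMgCl·LiCl, THF, 0 °C; DMF, 0 °C to rt; aq NH4Cl
Reagents that add atoms: N,N-dimethylformamide CN(C)C=O
Why: Directed ortho-magnesiation with an ester-tolerant hindered amide base takes place at the most acidic C–H, flanked by fluorine and the coordinating ester, and the arylmagnesium is formylated by DMF.

Step 8
Reactants: 2 methyl 2-hydroxy-4-methoxy-3,6-dimethylbenzoate; 11 tert-butyl 6-(allyloxy)-5-{[(tert-butyldimethylsilyl)oxy]methyl}-3-fluoro-2-formylbenzoate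
Product: 12 tert-butyl 6-(allyloxy)-5-{[(tert-butyldimethylsilyl)oxy]methyl}-2-formyl-3-[3-methoxy-6-(methoxycarbonyl)-2,5-dimethylphenoxy]benzoate
Conditions: Cs2CO3, DMSO, 90 °C
Reagents that add atoms: none
Why: SNAr; the ortho formyl group stabilises the Meisenheimer adduct and the caesium phenoxide of 2 displaces fluoride.

Step 9
Reactants: 12 the diaryl ether with ring A methyl ester
Product: 13 2-[4-(allyloxy)-3-(tert-butoxycarbonyl)-5-{[(tert-butyldimethylsilyl)oxy]methyl}-2-formylphenoxy]-4-methoxy-3,6-dimethylbenzoic acid
Conditions: LiI, pyridine, reflux; then cold 0.5 M HCl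
Reagents that add atoms: none
Why: SN2 dealkylation by iodide at the methyl carbon avoids acyl attack on the doubly ortho-substituted ester and cannot touch the tert-butyl ester (any allyl ether lost here converges in step 10).

Step 10
Reactants: 13 the ring A acid with ring B allyl ether
Product: 14 2-[3-(tert-butoxycarbonyl)-5-{[(tert-butyldimethylsilyl)oxy]methyl}-2-formyl-4-hydroxyphenoxy]-4-methoxy-3,6-dimethylbenzoic acid
Conditions: Pd(PPh3)4 (5 mol%), morpholine, THF, rt
Reagents that add atoms: none
Why: Tsuji–Trost deallylation; zerovalent palladium ionises the allyl aryl ether and morpholine captures the π-allyl complex, a neutral process that spares the aldehyde, silyl ether and tert-butyl ester.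

Step 11
Reactants: 14 the diaryl ether acid with free ring B para-aryloxyphenol
Product: 17 tert-butyl 9-{[(tert-butyldimethylsilyl)oxy]methyl}-6-formyl-8-hydroxy-3-methoxy-1,4-dimethyl-11-oxo-11H-dibenzo[b,e][1,4]dioxepine-7-carboxylate, via spiro quinone monoketal lactone 15 (not isolated), via trifluoroacetoxy ketal acid 16 (not isolated)
Conditions: PhI(OAc)2 (1.05 equiv), (CF3)2CHOH/CH2Cl2, 0 °C; aq NaHCO3 wash; then CF3CO2H (2 equiv), CH2Cl2, 4 Å sieves, 0 °C to rt
Reagents that add atoms: none
Why: Proposed new method: ligand exchange of the ring B phenol at trivalent iodine and loss of iodobenzene give a phenoxenium ion stabilised by the para aryloxy oxygen, and the ring A carboxyl group traps it at that para (ipso) carbon in a 6-exo closure to the spiro quinone monoketal lactone 15. Because the six-membered lactone holds its ester s-trans, the carbonyl oxygen cannot bridge to the neighbouring carbon as it does in the open-chain quinol acetate rearrangement, so the 1,2-acyloxy shift is designed as an acid-catalysed dissociative relay: CF3CO2H exchanges reversibly with the ketal acyloxy group to give 16 with a free ring A acid, this acid adds 1,4 to the protonated dienone at the CH β-carbon (7-exo closure of the dioxepinone), trifluoroacetate, the best leaving group on the ketal carbon, departs to leave the cation on the carbon that keeps the aryl ether oxygen, and loss of the CH proton restores ring B; a direct three-centre shift of the acyloxy oxygen would end at the same compound. The closest known reactions are the PhI(OAc)2 oxidation of para-alkoxyphenols to quinone monoketals, the oxidative spirolactonisation of phenol-tethered acids, the acid-promoted 1,2-acyloxy shift of quinol acetates and the Thiele–Winter acetoxylation of quinones. The net result is that the six-membered spirolactone is expanded by one atom to the seven-membered lactone while the aryl ester C–O bond forms; no stereocentre is created (the spiro centre of 15 is racemic and is lost again). The step needs chemoselectivity for ring B, secured because only ring B has a free phenol for the iodine reagent, and site selectivity for the CH carbon next to the ketal carbon, secured because the other β-carbon bears the formyl group and cannot re-aromatise and every other ring B position is substituted; acetic acid from the oxidant is washed out before the acid stage so that acetate is not transferred in place of the ring A acyloxy group.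

Step 12
Reactants: 17 the depsidone with tert-butyl ester, silyl ether and free aldehyde
Product: 19 racemic lactol (3-hydroxyphthalide ring closed between the 7-carboxyl and 6-formyl groups, 8-OH and 9-CH2OH free), via formyl acid 18 (not isolated)
Conditions: CF3CO2H/CH2Cl2/H2O (10:10:1), 0 °C to rt
Reagents that add atoms: none
Why: Acidolysis removes the tert-butyl ester and the silyl ether, and the freed carboxylic acid adds to the neighbouring formyl group (ring–chain tautomerism of a 2-formylbenzoic acid) to close the five-membered lactol as the racemate.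

Step 13
Reactants: 19 racemic lactol
Product: 20 (R)-triacetate (acetates on the lactol oxygen, the phenol and the primary alcohol)
Conditions: Ac2O (4 equiv), iPr2NEt, chiral bicyclic imidazole acyl-transfer catalyst (7-benzyloxy-6,7-dihydro-5H-pyrrolo[1,2-a]imidazole, 10 mol%, the antipode that acetylates the R lactol), toluene, −20 °C
Reagents that add atoms: acetic anhydride CC(=O)OC(C)=O
Why: Acylative dynamic kinetic resolution; the lactol epimerises through its ring-opened formyl carboxylate faster than it is acylated, the chiral N-acylimidazolium acetylates the (R)-lactol preferentially and so sets the only stereocentre, and the primary alcohol and phenol are simply capped.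

Step 14
Reactants: 20 (R)-triacetate
Product: 21 the target, (R)-lactol with free phenol and hydroxymethyl group
Conditions: immobilised Candida antarctica lipase B, 1-butanol, tert-butyl methyl ether, 25 °C
Reagents that add atoms: none
Why: Lipase-catalysed transesterification to butanol cleaves each acetate at the acyl C–O bond in a neutral, non-aqueous medium, so the acetal C–O bond and the configuration of the lactol carbon are not touched.

**Compound list**

1 | methyl 2,4-dihydroxy-3,6-dimethylbenzoate | COC(=O)c1c(C)cc(O)c(C)c1O | starting material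
2 | methyl 2-hydroxy-4-methoxy-3,6-dimethylbenzoate | COC(=O)c1c(C)cc(OC)c(C)c1O | intermediate
3 | 5-fluoro-2-hydroxybenzoic acid | O=C(O)c1cc(F)ccc1O | starting material
4 | Duff iminium, drawn in its simplest form as 5-fluoro-2-hydroxy-3-(iminomethyl)benzoic acid | O=C(O)c1cc(F)cc(C=N)c1O | intermediate
5 | 5-fluoro-3-formyl-2-hydroxybenzoic acid | O=C(O)c1cc(F)cc(C=O)c1O | intermediate
6 | tert-butyl 5-fluoro-3-formyl-2-hydroxybenzoate | CC(C)(C)OC(=O)c1cc(F)cc(C=O)c1O | intermediate
7 | tert-butyl 2-(allyloxy)-5-fluoro-3-formylbenzoate | CC(C)(C)OC(=O)c1cc(F)cc(C=O)c1OCC=C | intermediate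
8 | tert-butyl 2-(allyloxy)-5-fluoro-3-(hydroxymethyl)benzoate | CC(C)(C)OC(=O)c1cc(F)cc(CO)c1OCC=C | intermediate
9 | tert-butyl 2-(allyloxy)-3-{[(tert-butyldimethylsilyl)oxy]methyl}-5-fluorobenzoate | CC(C)(C)OC(=O)c1cc(F)cc(CO[Si](C)(C)C(C)(C)C)c1OCC=C | intermediate
10 | arylmagnesium chloride of 9, metalated between fluorine and the ester | CC(C)(C)OC(=O)c1c([Mg]Cl)c(F)cc(CO[Si](C)(C)C(C)(C)C)c1OCC=C | intermediate
11 | tert-butyl 6-(allyloxy)-5-{[(tert-butyldimethylsilyl)oxy]methyl}-3-fluoro-2-formylbenzoate | CC(C)(C)OC(=O)c1c(C=O)c(F)cc(CO[Si](C)(C)C(C)(C)C)c1OCC=C | intermediate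
12 | tert-butyl 6-(allyloxy)-5-{[(tert-butyldimethylsilyl)oxy]methyl}-2-formyl-3-[3-methoxy-6-(methoxycarbonyl)-2,5-dimethylphenoxy]benzoate | COC(=O)c1c(C)cc(OC)c(C)c1Oc1cc(CO[Si](C)(C)C(C)(C)C)c(OCC=C)c(C(=O)OC(C)(C)C)c1C=O | intermediate
13 | 2-[4-(allyloxy)-3-(tert-butoxycarbonyl)-5-{[(tert-butyldimethylsilyl)oxy]methyl}-2-formylphenoxy]-4-methoxy-3,6-dimethylbenzoic acid | COc1cc(C)c(C(=O)O)c(c1C)Oc1cc(CO[Si](C)(C)C(C)(C)C)c(OCC=C)c(C(=O)OC(C)(C)C)c1C=O | intermediate
14 | 2-[3-(tert-butoxycarbonyl)-5-{[(tert-butyldimethylsilyl)oxy]methyl}-2-formyl-4-hydroxyphenoxy]-4-methoxy-3,6-dimethylbenzoic acid | COc1cc(C)c(C(=O)O)c(c1C)Oc1cc(CO[Si](C)(C)C(C)(C)C)c(O)c(C(=O)OC(C)(C)C)c1C=O | intermediate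
15 | spiro quinone monoketal lactone, tert-butyl 5'-{[(tert-butyldimethylsilyl)oxy]methyl}-2'-formyl-7-methoxy-5,8-dimethyl-4,4'-dioxo-4H-spiro[1,3-benzodioxine-2,1'-cyclohexa-2',5'-diene]-3'-carboxylate (racemic) | COc1cc(C)c2c(c1C)OC1(OC2=O)C=C(CO[Si](C)(C)C(C)(C)C)C(=O)C(C(=O)OC(C)(C)C)=C1C=O | intermediate
16 | trifluoroacetoxy ketal acid, 2-{[3-(tert-butoxycarbonyl)-5-{[(tert-butyldimethylsilyl)oxy]methyl}-2-formyl-4-oxo-1-(trifluoroacetoxy)cyclohexa-2,5-dien-1-yl]oxy}-4-methoxy-3,6-dimethylbenzoic acid (racemic) | COc1cc(C)c(C(=O)O)c(c1C)OC1(OC(=O)C(F)(F)F)C=C(CO[Si](C)(C)C(C)(C)C)C(=O)C(C(=O)OC(C)(C)C)=C1C=O | intermediate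
17 | tert-butyl 9-{[(tert-butyldimethylsilyl)oxy]methyl}-6-formyl-8-hydroxy-3-methoxy-1,4-dimethyl-11-oxo-11H-dibenzo[b,e][1,4]dioxepine-7-carboxylate | COc1cc(C)c2c(c1C)Oc1c(c(CO[Si](C)(C)C(C)(C)C)c(O)c(C(=O)OC(C)(C)C)c1C=O)OC2=O | intermediate
18 | 6-formyl-8-hydroxy-9-(hydroxymethyl)-3-methoxy-1,4-dimethyl-11-oxo-11H-dibenzo[b,e][1,4]dioxepine-7-carboxylic acid | COc1cc(C)c2c(c1C)Oc1c(c(CO)c(O)c(C(=O)O)c1C=O)OC2=O | intermediate
19 | racemic lactol of 18 (hydroxyphthalide ring from the 7-carboxyl and 6-formyl groups) | COc1cc(C)c2c(c1C)Oc1c(c(CO)c(O)c3c1C(O)OC3=O)OC2=O | intermediate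
20 | (R)-triacetate of 19 (lactol O-acetate, phenol acetate, acetoxymethyl) | COc1cc(C)c2c(c1C)Oc1c(c(COC(C)=O)c(OC(C)=O)c3c1[C@H](OC(C)=O)OC3=O)OC2=O | intermediate
21 | CNP0321962.1, the (R)-lactol depsidone with 3-methoxy-1,4-dimethyl ring A and 8-hydroxy-9-(hydroxymethyl) ring B | COc1cc(C)c2c(c1C)Oc1c(c(CO)c(O)c3c1[C@H](O)OC3=O)OC2=O | target

**Step count and risks**

Total steps: 14. Longest linear sequence: 13 steps (steps 2 to 14, from 5-fluoro-2-hydroxybenzoic acid).

Step 11 (new method). What may go wrong: transfer of the acyloxy group to the CH carbon may not outrun hydrolytic loss of ring A from the ketal, or the aryl ether oxygen may migrate in place of the acyloxy group. Fallback with known reactions, making the ester first and the ether second; it sets out from 11 and 2 and comes back at 17.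
- The aldehyde of 11 is masked with 1,2-bis(trimethylsilyloxy)ethane and catalytic Me3SiOTf as the dioxolane F1.
- The one remaining ring C–H, next to fluorine, is magnesiated with (TMP)2Mg·2LiCl, borylated with B(OMe)3 and oxidised with H2O2 to the phenol F2.
- Ester 2 is cleaved with BCl3 to 2-hydroxy-4-methoxy-3,6-dimethylbenzoic acid F3, which is coupled with F2 (DCC, catalytic DMAP) to the depside F4.
- Pyridinium tosylate in wet acetone frees the aldehyde to give the depside aldehyde F5.
- K2CO3 in DMSO closes the diaryl ether by intramolecular SNAr of the ring A phenoxide on the formyl-activated fluoride, giving the depsidone allyl ether F6.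
- Pd(PPh3)4 with morpholine removes the allyl group to give 17.

This detour also does without the intermolecular SNAr of step 8.

Step 13. What may go wrong: background acylation through the ring-opened carboxylate, or a poor fit of the hindered lactol to the small-molecule catalyst, erodes the enantioselectivity. Fallback by biocatalysis; it sets out from 19 and comes back at 21. An immobilised Burkholderia cepacia lipase with vinyl acetate and a trace of Et3N in tert-butyl methyl ether acetylates the primary alcohol and, with in situ epimerisation, one enantiomer of the lactol, leaving the chelated phenol free. This gives the (R)-diacetate F7, lipases of the other enantiopreference being screened if needed. The butanolysis conditions of step 14 then convert it into 21.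

Step 14. What may go wrong: the hindered aryl acetate resists the enzyme, or the lactol epimerises during a long contact time. Fallback by metal-catalysed unmasking; it sets out from 19 and comes back at 21. The resolution of step 13 is run with diallyl dicarbonate in place of acetic anhydride to give the tris(allyl carbonate) F8. It has the same spatial arrangement but is formally S, because the carbonate oxygen now outranks the ring oxygen. Pd(PPh3)4 with PhSiH3 in CH2Cl2 at 0 °C then removes all three allyloxycarbonyl groups under neutral, aprotic conditions and delivers 21.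

**Further compounds**

F1 | step 11 | tert-butyl 6-(allyloxy)-5-{[(tert-butyldimethylsilyl)oxy]methyl}-2-(1,3-dioxolan-2-yl)-3-fluorobenzoate | CC(C)(C)OC(=O)c1c(C2OCCO2)c(F)cc(CO[Si](C)(C)C(C)(C)C)c1OCC=C
F2 | step 11 | tert-butyl 6-(allyloxy)-5-{[(tert-butyldimethylsilyl)oxy]methyl}-2-(1,3-dioxolan-2-yl)-3-fluoro-4-hydroxybenzoate | CC(C)(C)OC(=O)c1c(C2OCCO2)c(F)c(O)c(CO[Si](C)(C)C(C)(C)C)c1OCC=C
F3 | step 11 | 2-hydroxy-4-methoxy-3,6-dimethylbenzoic acid | COc1cc(C)c(C(=O)O)c(O)c1C
F4 | step 11 | depside, aryl ester of F3 with the 4-hydroxyl of F2 (dioxolane intact) | COc1cc(C)c(C(=O)Oc2c(F)c(C3OCCO3)c(C(=O)OC(C)(C)C)c(OCC=C)c2CO[Si](C)(C)C(C)(C)C)c(O)c1C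
F5 | step 11 | depside aldehyde, F4 with the formyl group freed | COc1cc(C)c(C(=O)Oc2c(F)c(C=O)c(C(=O)OC(C)(C)C)c(OCC=C)c2CO[Si](C)(C)C(C)(C)C)c(O)c1C
F6 | step 11 | tert-butyl 8-(allyloxy)-9-{[(tert-butyldimethylsilyl)oxy]methyl}-6-formyl-3-methoxy-1,4-dimethyl-11-oxo-11H-dibenzo[b,e][1,4]dioxepine-7-carboxylate | COc1cc(C)c2c(c1C)Oc1c(c(CO[Si](C)(C)C(C)(C)C)c(OCC=C)c(C(=O)OC(C)(C)C)c1C=O)OC2=O
F7 | step 13 | (R)-diacetate of 19 (lactol O-acetate and acetoxymethyl, phenol free) | COc1cc(C)c2c(c1C)Oc1c(c(COC(C)=O)c(O)c3c1[C@H](OC(C)=O)OC3=O)OC2=O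
F8 | step 14 | tris(allyl carbonate) of 19, lactol carbon with the spatial arrangement of 21 (formally S) | COc1cc(C)c2c(c1C)Oc1c(c(COC(=O)OCC=C)c(OC(=O)OCC=C)c3c1[C@H](OC(=O)OCC=C)OC3=O)OC2=O
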